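**Retrosynthetic overview**

1. The strategy rests on the 2‑methyl‑4H‑pyran‑4‑one ring (O1, C2, C3, C4), fused to the phloroglucinol ring at C8a and C4a. C8a–O and C4a are read as the hydroxyl and iodine of an ortho‑iodophenol, C4 as CO, and C3, C2 and the methyl group as propyne.
2. Chrotacumine D 19 ⇐ 5‑O‑silyl ether 18 (desilylation) ⇐ iodophenol 13 + CO + propyne by palladium‑catalysed carbonylative annulation (C4a–C4, C4–C3, O1–C2) on the intact piperidinyl veratrate.
3. 13 ⇐ triol ester 11 (para‑selective silylation, then mono‑iodination) ⇐ tetraol 8 + veratroyl chloride (exhaustive acylation, then selective aminolysis of the aryl esters).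
4. 8 ⇐ (3S,4R)‑cis‑arylpiperidinol 7 (demethylation) ⇐ 1,3,5‑trimethoxybenzene + 1‑methylpiperidin‑4‑one (condensation, hydroboration–oxidation, Swern oxidation, cis‑selective reduction, resolution).
5. Ring order: the benzene and piperidine rings are bought in; the pyranone ring is the only ring made and is closed in step 10, one step before the end.

Key step: step 10

Assumption: in step 5 the (3S,4R)‑amino alcohol is taken to form the less soluble salt with O,O′‑dibenzoyl‑D‑tartaric acid; should the other diastereomeric salt crystallise, the L‑acid is used in the same way.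

**Route**

Step 1
Reactants: 1 1,3,5‑trimethoxybenzene; 2 1‑methylpiperidin‑4‑one
Product: 3 1‑methyl‑4‑(2,4,6‑trimethoxyphenyl)‑1,2,3,6‑tetrahydropyridine
Conditions: HCl (g), AcOH, rt → 90 °C
Reagents that add atoms: none
Why: Acid‑mediated Friedel–Crafts hydroxyalkylation of the electron‑rich arene by the protonated ketone, followed by dehydration of the tertiary benzylic carbinol to the conjugated alkene; the threefold symmetry of 1 allows only one regioisomer.

Step 2
Reactants: 3 1‑methyl‑4‑(2,4,6‑trimethoxyphenyl)‑1,2,3,6‑tetrahydropyridine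
Product: 4 rac‑trans‑1‑methyl‑4‑(2,4,6‑trimethoxyphenyl)piperidin‑3‑ol
Conditions: BH3·THF (3 equiv), THF, 0 → 50 °C; conc. HCl, 50 °C; then aq. NaOH, 30% H2O2, 50 °C
Reagents that add atoms: hydrogen peroxide, OO
Why: Hydroboration–oxidation: syn addition places boron on the less substituted C3 and hydrogen on the benzylic C4, and oxidation with retention should give the trans amino alcohol as a racemate (the acid treatment breaks the amine–borane complex).

Step 3
Reactants: 4 rac‑trans‑1‑methyl‑4‑(2,4,6‑trimethoxyphenyl)piperidin‑3‑ol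
Product: 5 rac‑1‑methyl‑4‑(2,4,6‑trimethoxyphenyl)piperidin‑3‑one
Conditions: (COCl)2, DMSO, CH2Cl2, −78 °C; Et3N, −78 °C → rt
Reagents that add atoms: none
Why: Swern oxidation converts the secondary alcohol into the ketone under non‑acidic, low‑temperature conditions that the tertiary amine and the electron‑rich arene tolerate; the configurational lability of the α‑aryl centre of 5 is harmless in the racemic series.

Step 4
Reactants: 5 rac‑1‑methyl‑4‑(2,4,6‑trimethoxyphenyl)piperidin‑3‑one
Product: 6 rac‑cis‑1‑methyl‑4‑(2,4,6‑trimethoxyphenyl)piperidin‑3‑ol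
Conditions: LiBH(s‑Bu)3 (L‑Selectride, 1.3 equiv), THF, −78 °C; aq. NH4Cl, acid–base extraction
Reagents that add atoms: none
Why: Diastereoselective ketone reduction with a bulky hydride: LiBH(s‑Bu)3 should attack the carbonyl face remote from the neighbouring 2,4,6‑trimethoxyphenyl group (equatorial attack on the chair with equatorial aryl), which sets the C3 hydroxyl cis to the aryl group in the racemate.

Step 5
Reactants: 6 rac‑cis‑1‑methyl‑4‑(2,4,6‑trimethoxyphenyl)piperidin‑3‑ol
Product: 7 (3S,4R)‑1‑methyl‑4‑(2,4,6‑trimethoxyphenyl)piperidin‑3‑ol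
Conditions: O,O′‑dibenzoyl‑D‑tartaric acid (1 equiv), MeOH, recrystallise; then aq. NaOH, CH2Cl2
Reagents that add atoms: none
Why: Classical resolution by crystallisation of diastereomeric salts of the basic amino alcohol, which fixes the absolute configuration (3S,4R) without touching either stereocentre; the configuration is to be confirmed on the salt by X‑ray analysis.

Step 6
Reactants: 7 (3S,4R)‑1‑methyl‑4‑(2,4,6‑trimethoxyphenyl)piperidin‑3‑ol
Product: 8 2‑[(3S,4R)‑3‑hydroxy‑1‑methylpiperidin‑4‑yl]benzene‑1,3,5‑triol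
Conditions: BBr3 (8 equiv), CH2Cl2, −78 °C → rt; MeOH, 0 °C; evaporate (hydrobromide, used crude under Ar)
Reagents that add atoms: none
Why: Lewis acid cleavage of the three aryl methyl ethers (O–B complexation, then bromide attack on methyl); the amine and the alcohol bind boron and are released on methanolysis, no stereocentre is involved, and demethylation has to precede esterification because the veratrate carries methyl ethers of its own.

Step 7
Reactants: 8 2‑[(3S,4R)‑3‑hydroxy‑1‑methylpiperidin‑4‑yl]benzene‑1,3,5‑triol; 9 3,4‑dimethoxybenzoyl chloride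
Product: 11 (3S,4R)‑1‑methyl‑4‑(2,4,6‑trihydroxyphenyl)piperidin‑3‑yl 3,4‑dimethoxybenzoate, via tetrakis‑veratrate 10 (not isolated)
Conditions: 9 (5 equiv), DMAP (0.2 equiv), pyridine, 0 → 40 °C, Ar; then pyrrolidine (12 equiv), 0 °C → rt; AcOH quench
Reagents that add atoms: none
Why: Exhaustive DMAP‑catalysed O‑acylation followed by chemoselective aminolysis: a direct mono‑acylation would favour the phenols over the hindered secondary alcohol, so all four hydroxyls are esterified and pyrrolidine should then cleave only the three aryl esters (phenoxide leaving groups), leaving the hindered alkyl veratrate with C3 configuration retained.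

Step 8
Reactants: 11 (3S,4R)‑1‑methyl‑4‑(2,4,6‑trihydroxyphenyl)piperidin‑3‑yl 3,4‑dimethoxybenzoate
Product: 12 (3S,4R)‑4‑[2,6‑dihydroxy‑4‑(triisopropylsilyloxy)phenyl]‑1‑methylpiperidin‑3‑yl 3,4‑dimethoxybenzoate
Conditions: i‑Pr3SiCl (1.05 equiv), imidazole (2.5 equiv), DMF, 0 °C
Reagents that add atoms: chlorotriisopropylsilane, CC(C)[Si](Cl)(C(C)C)C(C)C
Why: Sterically controlled silyl ether formation: the para hydroxyl lies between two ring hydrogens whereas each ortho hydroxyl is crowded by the piperidinyl veratrate, so one equivalent of the bulky silyl chloride should react at the para oxygen; unlike a chloromethyl ether, a silyl chloride cannot quaternise the N‑methylpiperidine irreversibly.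

Step 9
Reactants: 12 (3S,4R)‑4‑[2,6‑dihydroxy‑4‑(triisopropylsilyloxy)phenyl]‑1‑methylpiperidin‑3‑yl 3,4‑dimethoxybenzoate
Product: 13 (3S,4R)‑4‑[2,6‑dihydroxy‑3‑iodo‑4‑(triisopropylsilyloxy)phenyl]‑1‑methylpiperidin‑3‑yl 3,4‑dimethoxybenzoate
Conditions: I2 (1.0 equiv, slow addition), NaHCO3, THF–H2O, 0 °C
Reagents that add atoms: iodine, II
Why: Electrophilic aromatic iodination of the phenol: the two free ring positions are interchanged by rotation about the aryl–piperidine bond, so mono‑iodination can give only one constitutional isomer, with iodine between a free hydroxyl and the silyl ether; one equivalent at 0 °C limits di‑iodination and the bicarbonate buffer spares the silyl ether and the ester.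

Step 10
Reactants: 13 (3S,4R)‑4‑[2,6‑dihydroxy‑3‑iodo‑4‑(triisopropylsilyloxy)phenyl]‑1‑methylpiperidin‑3‑yl 3,4‑dimethoxybenzoate; 14 propyne; 15 carbon monoxide
Product: 18 (3S,4R)‑4‑[7‑hydroxy‑2‑methyl‑4‑oxo‑5‑(triisopropylsilyloxy)‑4H‑chromen‑8‑yl]‑1‑methylpiperidin‑3‑yl 3,4‑dimethoxybenzoate (5‑O‑triisopropylsilyl‑chrotacumine D), via aryl ynone 16 (not isolated), via enaminone 17 (not isolated)
Conditions: PdCl2(PPh3)2 (5 mol %), Et2NH–THF (1:2), propyne (5 equiv), CO (5 bar), 60 °C, autoclave
Reagents that add atoms: diethylamine, CCNCC (its atoms stand only in intermediate 17 and leave again on ring closure)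
Why: Carbonylative Sonogashira coupling followed by amine‑mediated annulation, the known palladium‑catalysed route from ortho‑iodophenols, CO and terminal alkynes to chromones: PdCl2(PPh3)2 is reduced in situ to zerovalent palladium, which inserts into the C–I bond of 13; CO insertion gives an aroylpalladium iodide, and the acetylide formed from propyne and Et2NH is transferred and reductively eliminated to give ynone 16 (C4a–C4 and C4–C3 formed). Et2NH then adds to the ynone to give the vinylogous amide 17, and the adjacent phenol oxygen closes the pyranone ring by 6‑endo‑trig addition to the β‑carbon with loss of Et2NH (O1–C2 formed). No stereocentre is created, and the two piperidine stereocentres are remote from any acidic or electrophilic site under these conditions. Three selectivities are needed: CO insertion ahead of direct alkynylation (secured by CO pressure and the absence of copper), 6‑endo over 5‑exo (aurone) closure (secured because the amine adduct 17 offers only its β‑carbon to the phenol), and the sense of ring fusion (secured because the acyl group stands between one free hydroxyl and the silylated oxygen, while the second free hydroxyl is para to it and cannot reach). The ester, the silyl ether and the tertiary amine should be inert to CO, the amine base and the catalyst at 60 °C.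

Step 11
Reactants: 18 5‑O‑triisopropylsilyl‑chrotacumine D
Product: 19 chrotacumine D, (3S,4R)‑4‑(5,7‑dihydroxy‑2‑methyl‑4‑oxo‑4H‑chromen‑8‑yl)‑1‑methylpiperidin‑3‑yl 3,4‑dimethoxybenzoate
Conditions: Bu4NF (1.2 equiv), AcOH (1.2 equiv), THF, 0 °C
Reagents that add atoms: none
Why: Fluoride‑mediated desilylation of the aryl silyl ether (driven by the Si–F bond), buffered with acetic acid so that the alkyl ester, the chromone and both stereocentres are untouched.

**Compound list**

1 | 1,3,5‑trimethoxybenzene | COc1cc(OC)cc(OC)c1 | starting material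
2 | 1‑methylpiperidin‑4‑one | CN1CCC(=O)CC1 | starting material
3 | 1‑methyl‑4‑(2,4,6‑trimethoxyphenyl)‑1,2,3,6‑tetrahydropyridine | CN1CC=C(CC1)c1c(OC)cc(OC)cc1OC | intermediate
4 | rac‑trans‑(3R,4R)/(3S,4S)‑1‑methyl‑4‑(2,4,6‑trimethoxyphenyl)piperidin‑3‑ol (racemate, both enantiomers written) | O[C@H]1CN(C)CC[C@@H]1c1c(OC)cc(OC)cc1OC.O[C@@H]1CN(C)CC[C@H]1c1c(OC)cc(OC)cc1OC | intermediate
5 | rac‑1‑methyl‑4‑(2,4,6‑trimethoxyphenyl)piperidin‑3‑one | O=C1CN(C)CCC1c1c(OC)cc(OC)cc1OC | intermediate
6 | rac‑cis‑(3S,4R)/(3R,4S)‑1‑methyl‑4‑(2,4,6‑trimethoxyphenyl)piperidin‑3‑ol (racemate, both enantiomers written) | O[C@@H]1CN(C)CC[C@@H]1c1c(OC)cc(OC)cc1OC.O[C@H]1CN(C)CC[C@H]1c1c(OC)cc(OC)cc1OC | intermediate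
7 | (3S,4R)‑1‑methyl‑4‑(2,4,6‑trimethoxyphenyl)piperidin‑3‑ol | O[C@@H]1CN(C)CC[C@@H]1c1c(OC)cc(OC)cc1OC | intermediate
8 | 2‑[(3S,4R)‑3‑hydroxy‑1‑methylpiperidin‑4‑yl]benzene‑1,3,5‑triol | O[C@@H]1CN(C)CC[C@@H]1c1c(O)cc(O)cc1O | intermediate
9 | 3,4‑dimethoxybenzoyl chloride | COc1ccc(C(=O)Cl)cc1OC | starting material
10 | (3S,4R)‑1‑methyl‑4‑[2,4,6‑tris(3,4‑dimethoxybenzoyloxy)phenyl]piperidin‑3‑yl 3,4‑dimethoxybenzoate | COc1ccc(C(=O)O[C@@H]2CN(C)CC[C@@H]2c2c(OC(=O)c3ccc(OC)c(OC)c3)cc(OC(=O)c3ccc(OC)c(OC)c3)cc2OC(=O)c2ccc(OC)c(OC)c2)cc1OC | intermediate (not isolated)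
11 | (3S,4R)‑1‑methyl‑4‑(2,4,6‑trihydroxyphenyl)piperidin‑3‑yl 3,4‑dimethoxybenzoate | COc1ccc(C(=O)O[C@@H]2CN(C)CC[C@@H]2c2c(O)cc(O)cc2O)cc1OC | intermediate
12 | (3S,4R)‑4‑[2,6‑dihydroxy‑4‑(triisopropylsilyloxy)phenyl]‑1‑methylpiperidin‑3‑yl 3,4‑dimethoxybenzoate | COc1ccc(C(=O)O[C@@H]2CN(C)CC[C@@H]2c2c(O)cc(O[Si](C(C)C)(C(C)C)C(C)C)cc2O)cc1OC | intermediate
13 | (3S,4R)‑4‑[2,6‑dihydroxy‑3‑iodo‑4‑(triisopropylsilyloxy)phenyl]‑1‑methylpiperidin‑3‑yl 3,4‑dimethoxybenzoate | COc1ccc(C(=O)O[C@@H]2CN(C)CC[C@@H]2c2c(O)cc(O[Si](C(C)C)(C(C)C)C(C)C)c(I)c2O)cc1OC | intermediate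
14 | propyne | CC#C | starting material
15 | carbon monoxide | [C-]#[O+] | starting material
16 | (3S,4R)‑4‑[3‑(but‑2‑ynoyl)‑2,6‑dihydroxy‑4‑(triisopropylsilyloxy)phenyl]‑1‑methylpiperidin‑3‑yl 3,4‑dimethoxybenzoate | COc1ccc(C(=O)O[C@@H]2CN(C)CC[C@@H]2c2c(O)cc(O[Si](C(C)C)(C(C)C)C(C)C)c(C(=O)C#CC)c2O)cc1OC | intermediate (not isolated)
17 | (3S,4R)‑4‑{3‑[(E)‑3‑(diethylamino)but‑2‑enoyl]‑2,6‑dihydroxy‑4‑(triisopropylsilyloxy)phenyl}‑1‑methylpiperidin‑3‑yl 3,4‑dimethoxybenzoate | COc1ccc(C(=O)O[C@@H]2CN(C)CC[C@@H]2c2c(O)cc(O[Si](C(C)C)(C(C)C)C(C)C)c(C(=O)/C=C(\C)N(CC)CC)c2O)cc1OC | intermediate (not isolated)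
18 | (3S,4R)‑4‑[7‑hydroxy‑2‑methyl‑4‑oxo‑5‑(triisopropylsilyloxy)‑4H‑chromen‑8‑yl]‑1‑methylpiperidin‑3‑yl 3,4‑dimethoxybenzoate | COc1ccc(C(=O)O[C@@H]2CN(C)CC[C@@H]2c2c(O)cc(O[Si](C(C)C)(C(C)C)C(C)C)c3c(=O)cc(C)oc23)cc1OC | intermediate
19 | chrotacumine D | COc1ccc(C(=O)O[C@@H]2CN(C)CC[C@@H]2c2c(O)cc(O)c3c(=O)cc(C)oc23)cc1OC | target

**Step count and risks**

Total step count: 11. Longest linear sequence: 11 steps (1 and 2 to 19).

Steps most likely to fail:

1. Step 10 (key step). The aroylpalladium intermediate may be captured by diethylamine (amide formation), the arylpalladium may couple with propyne before CO insertion, or the silyl ether may be lost before ring closure, which would open the second cyclisation mode. The fallback sets out from 13 and comes back at 18, using the classical chromone construction from an ortho‑hydroxyacetophenone. Stille coupling of 13 with tributyl(1‑ethoxyvinyl)stannane (Pd(PPh3)4, dioxane, 95 °C) should give the aryl enol ether F1. Brief hydrolysis with 1 M HCl in THF at rt should give the ortho‑hydroxyacetophenone F2. Claisen condensation of the lithium polyanion of F2 (LiN(SiMe3)2, 4 equiv, THF, −78 → 0 °C) with ethyl acetate should give the 1,3‑diketone F3. Acid‑catalysed cyclodehydration (TsOH, toluene, 60 °C) should then close the pyranone ring to 18; if the acid also removes the silyl ether, 19 is reached directly.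

2. Step 8. Silylation may occur at a hindered ortho hydroxyl or twice, which would leave the wrong phenol beside the iodine later on. The fallback sets out from 11 and comes back at 12, replacing steric discrimination in a chemical silylation by enzymatic discrimination between esters. Peracetylation (Ac2O, pyridine) should give the triacetate F4. Lipase‑catalysed butanolysis (Candida antarctica lipase B, n‑BuOH, t‑BuOMe, 40 °C) should remove only the unhindered para acetate and give the monophenol diacetate F5. Silylation of its single free hydroxyl (i‑Pr3SiCl, imidazole, DMF) should give the silyl ether diacetate F6. Aminolysis of the two aryl acetates with pyrrolidine should then give 12.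

3. Step 5. The diastereomeric salts may co‑crystallise or differ too little in solubility, so that enrichment stalls and half of the material is lost at best. The fallback sets out from ketone 5 and comes back at 7, replacing steps 4 and 5 by one catalytic step and making no new compound (F0). Asymmetric transfer hydrogenation with dynamic kinetic resolution (RuCl(p‑cymene)(TsDPEN) in the enantiomeric form that delivers the 3S alcohol, HCO2H–Et3N, 30–40 °C) relies on the α‑aryl centre of 5 racemising through its enol while one enantiomer is reduced faster, as is known for 2‑arylcycloalkanones, which give cis alcohols.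

**Further compounds**

F1 | step 10 | (3S,4R)‑4‑[3‑(1‑ethoxyvinyl)‑2,6‑dihydroxy‑4‑(triisopropylsilyloxy)phenyl]‑1‑methylpiperidin‑3‑yl 3,4‑dimethoxybenzoate | COc1ccc(C(=O)O[C@@H]2CN(C)CC[C@@H]2c2c(O)cc(O[Si](C(C)C)(C(C)C)C(C)C)c(C(=C)OCC)c2O)cc1OC
F2 | step 10 | (3S,4R)‑4‑[3‑acetyl‑2,6‑dihydroxy‑4‑(triisopropylsilyloxy)phenyl]‑1‑methylpiperidin‑3‑yl 3,4‑dimethoxybenzoate | COc1ccc(C(=O)O[C@@H]2CN(C)CC[C@@H]2c2c(O)cc(O[Si](C(C)C)(C(C)C)C(C)C)c(C(C)=O)c2O)cc1OC
F3 | step 10 | (3S,4R)‑4‑[3‑(3‑oxobutanoyl)‑2,6‑dihydroxy‑4‑(triisopropylsilyloxy)phenyl]‑1‑methylpiperidin‑3‑yl 3,4‑dimethoxybenzoate | COc1ccc(C(=O)O[C@@H]2CN(C)CC[C@@H]2c2c(O)cc(O[Si](C(C)C)(C(C)C)C(C)C)c(C(=O)CC(C)=O)c2O)cc1OC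
F4 | step 8 | (3S,4R)‑1‑methyl‑4‑(2,4,6‑triacetoxyphenyl)piperidin‑3‑yl 3,4‑dimethoxybenzoate | COc1ccc(C(=O)O[C@@H]2CN(C)CC[C@@H]2c2c(OC(C)=O)cc(OC(C)=O)cc2OC(C)=O)cc1OC
F5 | step 8 | (3S,4R)‑4‑(2,6‑diacetoxy‑4‑hydroxyphenyl)‑1‑methylpiperidin‑3‑yl 3,4‑dimethoxybenzoate | COc1ccc(C(=O)O[C@@H]2CN(C)CC[C@@H]2c2c(OC(C)=O)cc(O)cc2OC(C)=O)cc1OC
F6 | step 8 | (3S,4R)‑4‑[2,6‑diacetoxy‑4‑(triisopropylsilyloxy)phenyl]‑1‑methylpiperidin‑3‑yl 3,4‑dimethoxybenzoate | COc1ccc(C(=O)O[C@@H]2CN(C)CC[C@@H]2c2c(OC(C)=O)cc(O[Si](C(C)C)(C(C)C)C(C)C)cc2OC(C)=O)cc1OC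
F0 | step 5 | none | none
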